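**Plan**
Retrosynthesis: the four phenols are masked as methyl ethers. Flavone ring C is opened at C4–C4a to a (Z)-β-aryloxycinnamic acid. The vinyl ether bond O1–C2 is then cut to a biaryl phenol and an arylpropiolate, and the biaryl bond (flavone C8–coumarin C6) to a coumarin boronate and 2-iodo-3,5-dimethoxyphenol.
Forward order: coumarin lactone ring (Pechmann), biaryl bond (Suzuki–Miyaura), O1–C2 (oxa-Michael), ring C (Friedel–Crafts acylation), fourfold demethylation.
Enabling feature: in ring A, O1 is attached to C8a. The two carbons ortho to it are C8, which already carries the coumarin-6-yl group, and C4a. The acyl carbon C4 can therefore bond only to C4a, which the oxygens at C5 and C7 activate.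
Stereochemistry: the target has no stereocentre. The only stereoelement on the way is the Z alkene of the cyclization precursor, set by anti addition of the phenoxide to the alkyne.

Key step: step 9

Assumption: the biaryl axis is drawn without configuration, so no atroposelective step is planned and the compound is made without control of axial chirality.

Step 1
Reactants: 1 4-bromoresorcinol; 2 DL-malic acid
Product: 4 6-bromo-7-hydroxycoumarin, via formylacetic acid 3 (not isolated)
Conditions: conc. H2SO4, 100–110 °C, then ice-water
Reagents that add atoms: none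
Why: In this von Pechmann coumarin synthesis, hot sulfuric acid decarbonylates malic acid to formylacetic acid, which condenses at C6 of the resorcinol (ortho to one hydroxyl, para to the other, with C4 blocked by bromine) and lactonizes.

Step 2
Reactants: 4 6-bromo-7-hydroxycoumarin
Product: 5 6-bromo-7-methoxycoumarin
Conditions: MeI, K2CO3, acetone, reflux
Reagents that add atoms: iodomethane, CI
Why: Williamson O-methylation of the acidic 7-hydroxyl should proceed under mild carbonate conditions that leave the lactone and the aryl bromide untouched.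

Step 3
Reactants: 5 6-bromo-7-methoxycoumarin
Product: 6 7-methoxy-6-(4,4,5,5-tetramethyl-1,3,2-dioxaborolan-2-yl)coumarin
Conditions: B2pin2, Pd(dppf)Cl2 (cat.), KOAc, 1,4-dioxane, 85 °C
Reagents that add atoms: bis(pinacolato)diboron, CC1(C)OB(OC1(C)C)B1OC(C)(C)C(C)(C)O1
Why: Miyaura borylation of an aryl bromide uses acetate as base, which is too weak to open the lactone or to trigger homocoupling.

Step 4
Reactants: 7 3,5-dimethoxyphenol
Product: 8 2-iodo-3,5-dimethoxyphenol
Conditions: NIS (1.0 equiv), MeCN, 0 °C
Reagents that add atoms: N-iodosuccinimide, O=C1CCC(=O)N1I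
Why: In this electrophilic aromatic iodination the two equivalent carbons ortho to the hydroxyl (each para to a methoxy group) are favoured statistically and sterically over C4, which lies between two methoxy groups, and a minor 4-iodo isomer would be removed by chromatography.

Step 5
Reactants: 6 7-methoxy-6-(4,4,5,5-tetramethyl-1,3,2-dioxaborolan-2-yl)coumarin; 8 2-iodo-3,5-dimethoxyphenol
Product: 9 6-(2-hydroxy-4,6-dimethoxyphenyl)-7-methoxycoumarin
Conditions: Pd(OAc)2 (cat.), SPhos, K3PO4, 1,4-dioxane–H2O, 90 °C
Reagents that add atoms: none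
Why: In this Suzuki–Miyaura coupling the bulky, electron-rich biarylphosphine supports oxidative addition of the electron-rich iodide to zerovalent palladium and reductive elimination of the tri-ortho-substituted biaryl, free phenols are tolerated, and any lactone opened by the aqueous base recloses on acidification during work-up.

Step 6
Reactants: 10 3-(4-methoxyphenyl)propiolic acid
Product: 11 tert-butyl 3-(4-methoxyphenyl)propiolate
Conditions: Cl3CC(=NH)Ot-Bu, CH2Cl2–cyclohexane, rt
Reagents that add atoms: tert-butyl 2,2,2-trichloroacetimidate, CC(C)(C)OC(=N)C(Cl)(Cl)Cl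
Why: Trichloroacetimidate esterification transfers the tert-butyl group to the carboxylic acid under nearly neutral conditions that spare the alkyne, and this ester can later be removed without hydroxide, which would attack the coumarin lactone.

Step 7
Reactants: 9 6-(2-hydroxy-4,6-dimethoxyphenyl)-7-methoxycoumarin; 11 tert-butyl 3-(4-methoxyphenyl)propiolate
Product: 12 tert-butyl (Z)-3-[3,5-dimethoxy-2-(7-methoxy-2-oxochromen-6-yl)phenoxy]-3-(4-methoxyphenyl)acrylate
Conditions: Cs2CO3 (0.5 equiv), dry DMF, 4 Å molecular sieves, 80 °C
Reagents that add atoms: none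
Why: In this base-catalysed oxa-Michael addition of a phenoxide to an arylpropiolate (the first stage of the Ruhemann flavone synthesis), attack at the β-carbon and anti protonation place the aryloxy and ester groups on the same side, and this Z isomer is also the less crowded one because anisyl and ester lie trans.

Step 8
Reactants: 12 tert-butyl (Z)-3-[3,5-dimethoxy-2-(7-methoxy-2-oxochromen-6-yl)phenoxy]-3-(4-methoxyphenyl)acrylate
Product: 13 (Z)-3-[3,5-dimethoxy-2-(7-methoxy-2-oxochromen-6-yl)phenoxy]-3-(4-methoxyphenyl)acrylic acid
Conditions: CF3CO2H–CH2Cl2 (1:3), 0 °C to rt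
Reagents that add atoms: none
Why: Acidolysis of the tert-butyl ester proceeds by loss of the tert-butyl cation as isobutene, and in the absence of water neither the vinyl ether nor the lactone can be hydrolysed.

Step 9
Reactants: 13 (Z)-3-[3,5-dimethoxy-2-(7-methoxy-2-oxochromen-6-yl)phenoxy]-3-(4-methoxyphenyl)acrylic acid
Product: 14 5,7-dimethoxy-8-(7-methoxy-2-oxochromen-6-yl)-2-(4-methoxyphenyl)chromen-4-one
Conditions: P2O5–MeSO3H (1:10 w/w), rt to 50 °C, then ice-water
Reagents that add atoms: none
Why: The dehydrating acid medium turns the carboxyl group into an acylium-type electrophile, ring A attacks it through the carbon that becomes C4a, and proton loss from the arenium ion completes the C4–C4a bond and the pyranone. This is an intramolecular Friedel–Crafts acylation, the cyclization stage of the Ruhemann flavone synthesis, for which sulfuric acid, polyphosphoric acid and P2O5–MeSO3H are established media. Ring C closes as a six-membered ring in 6-exo-trig mode at the activated acyl carbon (6-exo-dig if the free acylium ion reacts), with the arene bond C4a–C8a inside the new ring, and no stereocentre is formed. The selectivity needed is 8-aryl against 6-aryl flavone, and the substrate fixes it, because one carbon ortho to the ether oxygen is occupied by the coumarin while the open one is ortho to that oxygen and to one methoxy group and para to the other. The Z geometry puts the carboxyl group next to the aryloxy ring, and any E isomer can equilibrate by reversible protonation at the α-carbon, since its own closure onto the anisyl ring would have to occur meta to methoxy and give a strained indenone. The coumarin should not interfere, because its benzo ring is deactivated by the lactone, is stable to strong acid and could be reached only through an eight-membered ring.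

Step 10
Reactants: 14 5,7-dimethoxy-8-(7-methoxy-2-oxochromen-6-yl)-2-(4-methoxyphenyl)chromen-4-one
Product: 15 5,7-dihydroxy-8-(7-hydroxy-2-oxochromen-6-yl)-2-(4-hydroxyphenyl)chromen-4-one (target)
Conditions: BBr3 (excess), CH2Cl2, −78 °C to rt, then H2O
Reagents that add atoms: none
Why: In this Lewis-acid cleavage of aryl methyl ethers, boron binds each ether oxygen and bromide removes the methyl group by SN2, and the aprotic medium keeps both pyranone rings closed, so a Wessely–Moser shift of the aryl group from C8 to C6 is not expected.

**Compound list**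
1 | 4-bromoresorcinol | Oc1ccc(Br)c(O)c1 | starting material
2 | DL-malic acid | OC(CC(=O)O)C(=O)O | starting material
3 | formylacetic acid (3-oxopropanoic acid) | O=CCC(=O)O | intermediate
4 | 6-bromo-7-hydroxycoumarin | O=c1ccc2cc(Br)c(O)cc2o1 | intermediate
5 | 6-bromo-7-methoxycoumarin | COc1cc2oc(=O)ccc2cc1Br | intermediate
6 | 7-methoxy-6-(4,4,5,5-tetramethyl-1,3,2-dioxaborolan-2-yl)coumarin | COc1cc2oc(=O)ccc2cc1B1OC(C)(C)C(C)(C)O1 | intermediate
7 | 3,5-dimethoxyphenol | COc1cc(O)cc(OC)c1 | starting material
8 | 2-iodo-3,5-dimethoxyphenol | COc1cc(O)c(I)c(OC)c1 | intermediate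
9 | 6-(2-hydroxy-4,6-dimethoxyphenyl)-7-methoxycoumarin | COc1cc(O)c(c(OC)c1)-c1cc2ccc(=O)oc2cc1OC | intermediate
10 | 3-(4-methoxyphenyl)propiolic acid | COc1ccc(cc1)C#CC(=O)O | starting material
11 | tert-butyl 3-(4-methoxyphenyl)propiolate | COc1ccc(cc1)C#CC(=O)OC(C)(C)C | intermediate
12 | tert-butyl (Z)-3-[3,5-dimethoxy-2-(7-methoxy-2-oxochromen-6-yl)phenoxy]-3-(4-methoxyphenyl)acrylate | COc1ccc(cc1)/C(=C/C(=O)OC(C)(C)C)Oc1cc(OC)cc(OC)c1-c1cc2ccc(=O)oc2cc1OC | intermediate
13 | (Z)-3-[3,5-dimethoxy-2-(7-methoxy-2-oxochromen-6-yl)phenoxy]-3-(4-methoxyphenyl)acrylic acid | COc1ccc(cc1)/C(=C/C(=O)O)Oc1cc(OC)cc(OC)c1-c1cc2ccc(=O)oc2cc1OC | intermediate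
14 | 5,7-dimethoxy-8-(7-methoxy-2-oxochromen-6-yl)-2-(4-methoxyphenyl)chromen-4-one | COc1ccc(cc1)-c1cc(=O)c2c(OC)cc(OC)c(-c3cc4ccc(=O)oc4cc3OC)c2o1 | intermediate
15 | 5,7-dihydroxy-8-(7-hydroxy-2-oxochromen-6-yl)-2-(4-hydroxyphenyl)chromen-4-one | O=c1ccc2cc(-c3c(O)cc(O)c4c(=O)cc(-c5ccc(O)cc5)oc34)c(O)cc2o1 | target

Total step count: 10.
Longest linear sequence: 8 steps (1, 2, 3, 5, 7, 8, 9, 10).

**Steps most likely to fail**

Step 7. The conjugate addition may be too slow. The phenoxide is crowded by the neighbouring coumarinyl group, and the β-carbon of the alkyne is deactivated by the p-methoxyphenyl donor. Prolonged heating would then favour hydration of the alkyne or reversal of the addition. The fallback lowers the oxidation level of the acceptor to make it more electrophilic. It sets out from 9. Commercial 4-ethynylanisole is lithiated with n-BuLi and formylated with DMF to 3-(4-methoxyphenyl)prop-2-ynal F1. Phenol 9 is added to it with K2CO3 in MeCN at rt to give (Z)-3-[3,5-dimethoxy-2-(7-methoxy-2-oxochromen-6-yl)phenoxy]-3-(4-methoxyphenyl)prop-2-enal F2. Pinnick oxidation (NaClO2, NaH2PO4, 2-methyl-2-butene, t-BuOH–H2O) then leads back to the route at acid 13, so steps 6 and 8 are no longer needed.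

Step 5. Oxidative addition to the electron-rich, doubly ortho-substituted iodophenoxide and transmetalation of the hindered boronate may both be sluggish. Protodeboronation and reductive deiodination could then outrun the coupling. The fallback reverses the polarity and replaces boron by zinc. It sets out from 8 and 5. Phenol 8 is protected (MeOCH2Cl, i-Pr2NEt, CH2Cl2) as 2-iodo-1,5-dimethoxy-3-(methoxymethoxy)benzene F3. LiCl-promoted insertion of zinc dust in THF at 50 °C gives [2,4-dimethoxy-6-(methoxymethoxy)phenyl]zinc iodide F4. Negishi coupling with bromide 5 (Pd2(dba)3, RuPhos, THF, 60 °C) gives 6-[2,4-dimethoxy-6-(methoxymethoxy)phenyl]-7-methoxycoumarin F5. HCl in MeOH removes the acetal and returns to the route at 9, and step 3 is then not needed.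

Step 9. Protonation of the vinyl ether at the α-carbon, followed by expulsion of the phenol or by decarboxylation, may compete with acylation. Sulfonylation of the very electron-rich ring A is a further possible side reaction. The fallback forms the same C4–C4a bond first, intermolecularly, and closes ring C at O1–C2 instead. It sets out from 9. Chelation-directed Friedel–Crafts acetylation (Ac2O, BF3·OEt2, 70 °C) at the free carbon ortho to the hydroxyl gives 1-[2-hydroxy-4,6-dimethoxy-3-(7-methoxy-2-oxochromen-6-yl)phenyl]ethanone F6. Its enolate (LiN(SiMe3)2, THF, −78 °C) is acylated with 4-methoxybenzoyl chloride to give 1-[2-hydroxy-4,6-dimethoxy-3-(7-methoxy-2-oxochromen-6-yl)phenyl]-3-(4-methoxyphenyl)propane-1,3-dione F7. Cyclodehydration (cat. H2SO4, AcOH, 90 °C) returns to the route at 14.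

**Further compounds**
F1 | step 7 | 3-(4-methoxyphenyl)prop-2-ynal | COc1ccc(cc1)C#CC=O
F2 | step 7 | (Z)-3-[3,5-dimethoxy-2-(7-methoxy-2-oxochromen-6-yl)phenoxy]-3-(4-methoxyphenyl)prop-2-enal | COc1ccc(cc1)/C(=C/C=O)Oc1cc(OC)cc(OC)c1-c1cc2ccc(=O)oc2cc1OC
F3 | step 5 | 2-iodo-1,5-dimethoxy-3-(methoxymethoxy)benzene | COCOc1cc(OC)cc(OC)c1I
F4 | step 5 | [2,4-dimethoxy-6-(methoxymethoxy)phenyl]zinc iodide | COCOc1cc(OC)cc(OC)c1[Zn]I
F5 | step 5 | 6-[2,4-dimethoxy-6-(methoxymethoxy)phenyl]-7-methoxycoumarin | COCOc1cc(OC)cc(OC)c1-c1cc2ccc(=O)oc2cc1OC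
F6 | step 9 | 1-[2-hydroxy-4,6-dimethoxy-3-(7-methoxy-2-oxochromen-6-yl)phenyl]ethanone | CC(=O)c1c(O)c(-c2cc3ccc(=O)oc3cc2OC)c(OC)cc1OC
F7 | step 9 | 1-[2-hydroxy-4,6-dimethoxy-3-(7-methoxy-2-oxochromen-6-yl)phenyl]-3-(4-methoxyphenyl)propane-1,3-dione | COc1ccc(cc1)C(=O)CC(=O)c1c(O)c(-c2cc3ccc(=O)oc3cc2OC)c(OC)cc1OC
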